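## Retrosynthetic overview

1. Feature: in the middle (gallocatechin) unit, O3 and the aryl group on C4 (C8 of the lower catechin) are cis on pyran ring C, a relationship that cationic C4 arylation does not deliver. C4 is bonded to C4a, ortho to the phenolic O1 on C8a of ring A, so C4 is the methide carbon of an o-quinone methide of ring A.
2. Key disconnection: C3–C4 and O1–C2 of that pyran ring, formed together from the o-quinone methide and the isothiourea-bound enolate of benzyloxyketene, giving a cis-3-benzyloxy-4-aryl-dihydrocoumarin. The o-quinone methide comes from an o-hydroxybenzhydrol (8-lithio-pentabenzylcatechin plus a salicylaldehyde) activated as its sulfone.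
3. The lactone carbonyl becomes C2 with the ring kept closed: lactol, anomeric sulfone, then arylzinc delivery of the pyrogallol ring anti to the cis C3/C4 substituents (2,3-trans).
4. Last skeletal bond, C4 (upper unit)–C8 (middle unit): Lewis-acid arylation with a C8-bromo-capped 3-O-acetyl catechin C4 electrophile (3,4-trans), then deacetylation and global hydrogenolysis.
5. Ring order: the rings of the lower and upper units come intact from (+)-catechin; only the middle pyran ring is built (step 7).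

Key step: step 7

Assumption: (2S,3R)-HyperBTM [(2S,3R)-3-isopropyl-2-phenyl-3,4-dihydro-2H-benzo[4,5]thiazolo[3,2-a]pyrimidine] is taken as the catalyst enantiomer that gives the required (3S,4R) lactone; if a trial run shows the opposite sense, its enantiomer is used in the same way.

Assumption: the 2-ethoxyethoxy group of 24 and 25 is drawn 4β (cis to O3); its configuration has no consequence because C4 is ionised in step 16.

## Route

Step 1
Reactants: 1 (+)-catechin
Product: 2 5,7,3',4'-tetra-O-benzyl-(+)-catechin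
Conditions: BnBr (4.2 equiv), K2CO3, DMF, 0 °C → rt
Reagents that add atoms: benzyl bromide, BrCc1ccccc1
Why: Williamson etherification in which K2CO3 deprotonates only the four phenols, so the secondary C3 hydroxyl should stay free and no stereocentre is touched.

Step 2
Reactants: 2 5,7,3',4'-tetra-O-benzyl-(+)-catechin
Product: 3 3,5,7,3',4'-penta-O-benzyl-(+)-catechin
Conditions: NaH, BnBr, DMF, 0 °C → rt
Reagents that add atoms: benzyl bromide, BrCc1ccccc1
Why: Williamson etherification of the remaining secondary alcohol through its sodium alkoxide, which leaves C2 and C3 unchanged.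

Step 3
Reactants: 3 3,5,7,3',4'-penta-O-benzyl-(+)-catechin
Product: 4 8-bromo-3,5,7,3',4'-penta-O-benzyl-(+)-catechin
Conditions: NBS (1.0 equiv), CH2Cl2, −78 °C → rt
Reagents that add atoms: N-bromosuccinimide, O=C1CCC(=O)N1Br
Why: electrophilic aromatic bromination, expected at C8 of ring A because it is para to the C5 ether, ortho to O1 and the C7 ether, and less hindered than C6, which lies between two benzyloxy groups.

Step 4
Reactants: 5 2,4,6-trihydroxybenzaldehyde
Product: 6 4,6-bis(benzyloxy)-2-hydroxybenzaldehyde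
Conditions: BnBr (2.0 equiv), K2CO3, DMF, rt
Reagents that add atoms: benzyl bromide, BrCc1ccccc1
Why: Williamson etherification that should stop at the dibenzyl ether because the last hydroxyl is hydrogen-bonded to the formyl group and is much less nucleophilic.

Step 5
Reactants: 4 8-bromo-3,5,7,3',4'-penta-O-benzyl-(+)-catechin; 6 4,6-bis(benzyloxy)-2-hydroxybenzaldehyde
Product: 9 [4,6-bis(benzyloxy)-2-hydroxyphenyl](penta-O-benzylcatechin-8-yl)methanol (both carbinol epimers), via 8-lithio-penta-O-benzylcatechin 7 (not isolated), via sodium 3,5-bis(benzyloxy)-2-formylphenoxide 8 (not isolated)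
Conditions: 4, n-BuLi, THF, −78 °C; 6, NaH, THF, 0 °C; combine, −78 → 0 °C; then H2O
Reagents that add atoms: none
Why: bromine–lithium exchange followed by 1,2-addition of the aryllithium to the aldehyde, whose phenol is masked as the sodium phenoxide so that no aryllithium is quenched; the carbinol centre forms without control and is erased in step 7.

Step 6
Reactants: 9 [4,6-bis(benzyloxy)-2-hydroxyphenyl](penta-O-benzylcatechin-8-yl)methanol
Product: 10 3,5-bis(benzyloxy)-2-[(penta-O-benzylcatechin-8-yl)(p-tolylsulfonyl)methyl]phenol (both epimers)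
Conditions: p-TolSO2H (1.5 equiv), 4 Å MS, CH2Cl2, 0 °C → rt
Reagents that add atoms: p-toluenesulfinic acid, Cc1ccc(cc1)S(=O)O
Why: acid-mediated SN1 substitution in which the sulfinic acid ionises the doubly donor-stabilised benzhydrol and the sulfinate is captured at sulfur, giving a sulfone that releases the o-quinone methide under mild base whereas the free benzhydrol would only be acylated under the conditions of step 7.

Step 7
Reactants: 10 3,5-bis(benzyloxy)-2-[(penta-O-benzylcatechin-8-yl)(p-tolylsulfonyl)methyl]phenol; 11 benzyloxyacetyl chloride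
Product: 14 (3S,4R)-3,5,7-tris(benzyloxy)-4-(penta-O-benzylcatechin-8-yl)chroman-2-one (3,4-cis), via o-quinone methide 12 (not isolated), via benzyloxyketene 13 (not isolated)
Conditions: 11 (1.5 equiv, slow addition), (2S,3R)-HyperBTM (10 mol %), i-Pr2NEt (3.5 equiv), CH2Cl2, −40 → 0 °C; cold pH 7 buffer quench
Reagents that add atoms: none
Why: i-Pr2NEt deprotonates the phenol of 10, which expels sulfinate to give o-quinone methide 12, and dehydrochlorinates 11 to benzyloxyketene 13, which the isothiourea captures as the N-acylammonium (Z)-enolate held planar by the O···S contact; the enolate α-carbon adds to the methide carbon (C3–C4, ring A re-aromatised to the phenoxide) and the phenoxide then acylates the acylammonium carbon (O1–C2), releasing the catalyst. The closest known reaction type is the Lewis-base-catalysed formal [4+2] annulation of in situ o-quinone methides with ammonium enolates, which gives cis-3,4-dihydrocoumarins. The pyran ring is closed by 6-exo-trig lactonisation after the intermolecular Michael addition. C3 is set by the catalyst, whose stereodirecting phenyl group blocks one enolate face, and C4 is set relative to C3 by the compact endo-like approach that places the small benzyloxy group and the bulky di-ortho-substituted catechinyl group cis. The step needs cis selectivity and one absolute sense: the catechin stereocentres lie four or more bonds from the methide carbon, so the catalyst rather than the substrate should decide the face, and the methide carbon, made persistent by two electron-rich aryl rings, is the only soft electrophilic site of 12. The cold neutral quench protects the epimerisable C3–H of the cis lactone.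

Step 8
Reactants: 14 (3S,4R)-3,5,7-tris(benzyloxy)-4-(penta-O-benzylcatechin-8-yl)chroman-2-one
Product: 15 (3S,4R)-3,5,7-tris(benzyloxy)-4-(penta-O-benzylcatechin-8-yl)chroman-2-ol (both anomers)
Conditions: i-Bu2AlH (1.1 equiv), CH2Cl2, −78 °C; aq. potassium sodium tartrate
Reagents that add atoms: none
Why: partial reduction of a lactone with i-Bu2AlH, in which the aluminium hemiacetal persists at −78 °C and gives the lactol only on work-up, leaving C3 and C4 untouched and the anomeric centre as a mixture that is erased in step 12.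

Step 9
Reactants: 15 (3S,4R)-3,5,7-tris(benzyloxy)-4-(penta-O-benzylcatechin-8-yl)chroman-2-ol
Product: 16 (3S,4R)-3,5,7-tris(benzyloxy)-4-(penta-O-benzylcatechin-8-yl)-2-(phenylsulfonyl)chroman (both anomers)
Conditions: PhSO2H, CaCl2, CH2Cl2, rt
Reagents that add atoms: benzenesulfinic acid, O=S(O)c1ccccc1
Why: anomeric substitution of a lactol by a sulfinic acid through the cyclic oxocarbenium ion, giving a storable anomeric sulfone as the C2 leaving group with the ring intact.

Step 10
Reactants: 17 5-bromo-1,2,3-trimethoxybenzene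
Product: 18 5-bromobenzene-1,2,3-triol
Conditions: BBr3, CH2Cl2, −78 °C → rt; then H2O
Reagents that add atoms: none
Why: Lewis-acid cleavage of aryl methyl ethers by BBr3, which leaves the aryl bromide untouched.

Step 11
Reactants: 18 5-bromobenzene-1,2,3-triol
Product: 19 5-bromo-1,2,3-tris(benzyloxy)benzene
Conditions: BnBr (3.3 equiv), K2CO3, DMF, rt, under N2
Reagents that add atoms: benzyl bromide, BrCc1ccccc1
Why: Williamson etherification of the three phenols, which gives the ring B donor in the same benzyl protection as the rest of the molecule.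

Step 12
Reactants: 16 (3S,4R)-3,5,7-tris(benzyloxy)-4-(penta-O-benzylcatechin-8-yl)-2-(phenylsulfonyl)chroman; 19 5-bromo-1,2,3-tris(benzyloxy)benzene
Product: 22 undeca-O-benzyl-gallocatechin-(4β→8)-catechin (middle unit 2,3-trans-3,4-cis), via 3,4,5-tris(benzyloxy)phenylmagnesium bromide 20 (not isolated), via 3,4,5-tris(benzyloxy)phenylzinc bromide 21 (not isolated)
Conditions: 19, Mg, THF, rt; ZnBr2, THF, 0 °C; then 16, THF, 0 °C → rt
Reagents that add atoms: none
Why: substitution of an anomeric sulfone by an arylzinc reagent, in which the zinc Lewis acid ionises the C2–sulfonyl bond to the cyclic oxocarbenium ion and the aryl group is delivered to C2 on the face opposite the cis C3 benzyloxy and C4 aryl groups (anti to the adjacent C–O bond), which should set C2 as 2,3-trans while the O1–C2 bond made in step 7 is retained.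

Step 13
Reactants: 2 5,7,3',4'-tetra-O-benzyl-(+)-catechin
Product: 23 8-bromo-5,7,3',4'-tetra-O-benzyl-(+)-catechin
Conditions: NBS (1.0 equiv), CH2Cl2, −78 °C → rt
Reagents that add atoms: N-bromosuccinimide, O=C1CCC(=O)N1Br
Why: electrophilic aromatic bromination at C8 as in step 3, which caps the only strongly nucleophilic position of the future electrophile so that it cannot condense with itself.

Step 14
Reactants: 23 8-bromo-5,7,3',4'-tetra-O-benzyl-(+)-catechin
Product: 24 8-bromo-4β-(2-ethoxyethoxy)-5,7,3',4'-tetra-O-benzyl-(+)-catechin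
Conditions: DDQ (2 equiv), EtOCH2CH2OH (5 equiv), CH2Cl2, rt
Reagents that add atoms: 2-ethoxyethanol, CCOCCO
Why: DDQ benzylic oxidation, in which hydride abstraction at C4 gives the ring A-stabilised cation that is trapped by the alcohol; the new C4 centre is only a leaving-group carrier.

Step 15
Reactants: 24 8-bromo-4β-(2-ethoxyethoxy)-5,7,3',4'-tetra-O-benzyl-(+)-catechin
Product: 25 3-O-acetyl-8-bromo-4β-(2-ethoxyethoxy)-5,7,3',4'-tetra-O-benzyl-(+)-catechin
Conditions: Ac2O, pyridine, DMAP (cat.), rt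
Reagents that add atoms: acetic anhydride, CC(=O)OC(C)=O
Why: DMAP-catalysed acylation of the secondary alcohol, which installs a participating group on the β face next to C4.

Step 16
Reactants: 22 undeca-O-benzyl-gallocatechin-(4β→8)-catechin; 25 3-O-acetyl-8-bromo-4β-(2-ethoxyethoxy)-5,7,3',4'-tetra-O-benzyl-(+)-catechin
Product: 26 3-O-acetyl-8-bromo-tetra-O-benzylcatechin-(4α→8)-hexa-O-benzylgallocatechin-(4β→8)-penta-O-benzylcatechin
Conditions: 25 (1.5 equiv), BF3·OEt2 (0.3 equiv), CH2Cl2, −78 → −30 °C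
Reagents that add atoms: none
Why: Lewis-acid Friedel–Crafts-type arylation of a flavan-4-yl cation, in which BF3 ionises the 4-alkoxy group, the 3-acetoxy group covers the β face as an acetoxonium ion, and C8 of the middle unit of 22 (the most nucleophilic free ring A position, flanked by O1 and one ether only) attacks from the α face to give the 3,4-trans (4α→8) bond.

Step 17
Reactants: 26 3-O-acetyl-8-bromo-tetra-O-benzylcatechin-(4α→8)-hexa-O-benzylgallocatechin-(4β→8)-penta-O-benzylcatechin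
Product: 27 8-bromo-tetra-O-benzylcatechin-(4α→8)-hexa-O-benzylgallocatechin-(4β→8)-penta-O-benzylcatechin
Conditions: K2CO3 (cat.), MeOH/THF, rt
Reagents that add atoms: none
Why: base-catalysed transesterification (methanolysis) of the acetate, to which benzyl ethers, the aryl bromide and the interflavan bonds are inert.

Step 18
Reactants: 27 8-bromo-tetra-O-benzylcatechin-(4α→8)-hexa-O-benzylgallocatechin-(4β→8)-penta-O-benzylcatechin
Product: 28 catechin-(4α→8)-gallocatechin-(4β→8)-catechin (CNP0302529.2)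
Conditions: H2 (1 atm), Pd(OH)2/C, THF/MeOH/H2O, rt
Reagents that add atoms: none
Why: catalytic hydrogenolysis, which should cleave the fifteen benzyl ethers and the C8–Br bond in one operation without touching any stereocentre.

## Compound list

1 | (+)-catechin | Oc1cc(O)c2c(c1)O[C@H](c1ccc(O)c(O)c1)[C@@H](O)C2 | starting material
2 | 5,7,3',4'-tetra-O-benzyl-(+)-catechin | c9ccccc9COc1cc(OCc9ccccc9)c2c(c1)O[C@H](c1ccc(OCc9ccccc9)c(OCc9ccccc9)c1)[C@@H](O)C2 | intermediate
3 | 3,5,7,3',4'-penta-O-benzyl-(+)-catechin | c9ccccc9COc1cc(OCc9ccccc9)c2c(c1)O[C@H](c1ccc(OCc9ccccc9)c(OCc9ccccc9)c1)[C@@H](OCc9ccccc9)C2 | intermediate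
4 | 8-bromo-3,5,7,3',4'-penta-O-benzyl-(+)-catechin | c9ccccc9COc1cc(OCc9ccccc9)c2c(c1Br)O[C@H](c1ccc(OCc9ccccc9)c(OCc9ccccc9)c1)[C@@H](OCc9ccccc9)C2 | intermediate
5 | 2,4,6-trihydroxybenzaldehyde | O=Cc1c(O)cc(O)cc1O | starting material
6 | 4,6-bis(benzyloxy)-2-hydroxybenzaldehyde | O=Cc1c(O)cc(OCc9ccccc9)cc1OCc9ccccc9 | intermediate
7 | 8-lithio-penta-O-benzylcatechin | [Li]c1c(OCc9ccccc9)cc(OCc9ccccc9)c2c1O[C@H](c1ccc(OCc9ccccc9)c(OCc9ccccc9)c1)[C@@H](OCc9ccccc9)C2 | intermediate (not isolated)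
8 | sodium 3,5-bis(benzyloxy)-2-formylphenoxide | [Na+].[O-]c1cc(OCc9ccccc9)cc(OCc9ccccc9)c1C=O | intermediate (not isolated)
9 | [4,6-bis(benzyloxy)-2-hydroxyphenyl](penta-O-benzylcatechin-8-yl)methanol, carbinol epimers | OC(c1c(O)cc(OCc9ccccc9)cc1OCc9ccccc9)c1c(OCc9ccccc9)cc(OCc9ccccc9)c2c1O[C@H](c1ccc(OCc9ccccc9)c(OCc9ccccc9)c1)[C@@H](OCc9ccccc9)C2 | intermediate
10 | 3,5-bis(benzyloxy)-2-[(penta-O-benzylcatechin-8-yl)(p-tolylsulfonyl)methyl]phenol, epimers | Cc1ccc(cc1)S(=O)(=O)C(c1c(O)cc(OCc9ccccc9)cc1OCc9ccccc9)c1c(OCc9ccccc9)cc(OCc9ccccc9)c2c1O[C@H](c1ccc(OCc9ccccc9)c(OCc9ccccc9)c1)[C@@H](OCc9ccccc9)C2 | intermediate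
11 | benzyloxyacetyl chloride | O=C(Cl)COCc1ccccc1 | starting material
12 | o-quinone methide, 3,5-bis(benzyloxy)-6-[(penta-O-benzylcatechin-8-yl)methylidene]cyclohexa-2,4-dien-1-one | O=C1C=C(OCc9ccccc9)C=C(OCc9ccccc9)C1=Cc1c(OCc9ccccc9)cc(OCc9ccccc9)c2c1O[C@H](c1ccc(OCc9ccccc9)c(OCc9ccccc9)c1)[C@@H](OCc9ccccc9)C2 | intermediate (not isolated)
13 | benzyloxyketene | O=C=COCc1ccccc1 | intermediate (not isolated)
14 | (3S,4R)-3,5,7-tris(benzyloxy)-4-(penta-O-benzylcatechin-8-yl)chroman-2-one, 3,4-cis | c9ccccc9COc1cc(OCc9ccccc9)c2c(c1)OC(=O)[C@@H](OCc9ccccc9)[C@H]2c1c(OCc9ccccc9)cc(OCc9ccccc9)c2c1O[C@H](c1ccc(OCc9ccccc9)c(OCc9ccccc9)c1)[C@@H](OCc9ccccc9)C2 | intermediate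
15 | (3S,4R)-3,5,7-tris(benzyloxy)-4-(penta-O-benzylcatechin-8-yl)chroman-2-ol, anomers | c9ccccc9COc1cc(OCc9ccccc9)c2c(c1)OC(O)[C@@H](OCc9ccccc9)[C@H]2c1c(OCc9ccccc9)cc(OCc9ccccc9)c2c1O[C@H](c1ccc(OCc9ccccc9)c(OCc9ccccc9)c1)[C@@H](OCc9ccccc9)C2 | intermediate
16 | (3S,4R)-3,5,7-tris(benzyloxy)-4-(penta-O-benzylcatechin-8-yl)-2-(phenylsulfonyl)chroman, anomers | c9ccccc9COc1cc(OCc9ccccc9)c2c(c1)OC(S(=O)(=O)c1ccccc1)[C@@H](OCc9ccccc9)[C@H]2c1c(OCc9ccccc9)cc(OCc9ccccc9)c2c1O[C@H](c1ccc(OCc9ccccc9)c(OCc9ccccc9)c1)[C@@H](OCc9ccccc9)C2 | intermediate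
17 | 5-bromo-1,2,3-trimethoxybenzene | COc1cc(Br)cc(OC)c1OC | starting material
18 | 5-bromobenzene-1,2,3-triol | Oc1cc(Br)cc(O)c1O | intermediate
19 | 5-bromo-1,2,3-tris(benzyloxy)benzene | Brc1cc(OCc9ccccc9)c(OCc9ccccc9)c(OCc9ccccc9)c1 | intermediate
20 | 3,4,5-tris(benzyloxy)phenylmagnesium bromide | Br[Mg]c1cc(OCc9ccccc9)c(OCc9ccccc9)c(OCc9ccccc9)c1 | intermediate (not isolated)
21 | 3,4,5-tris(benzyloxy)phenylzinc bromide | Br[Zn]c1cc(OCc9ccccc9)c(OCc9ccccc9)c(OCc9ccccc9)c1 | intermediate (not isolated)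
22 | undeca-O-benzyl-gallocatechin-(4β→8)-catechin | c9ccccc9COc1cc(OCc9ccccc9)c2c(c1)O[C@H](c1cc(OCc9ccccc9)c(OCc9ccccc9)c(OCc9ccccc9)c1)[C@@H](OCc9ccccc9)[C@H]2c1c(OCc9ccccc9)cc(OCc9ccccc9)c2c1O[C@H](c1ccc(OCc9ccccc9)c(OCc9ccccc9)c1)[C@@H](OCc9ccccc9)C2 | intermediate
23 | 8-bromo-5,7,3',4'-tetra-O-benzyl-(+)-catechin | c9ccccc9COc1cc(OCc9ccccc9)c2c(c1Br)O[C@H](c1ccc(OCc9ccccc9)c(OCc9ccccc9)c1)[C@@H](O)C2 | intermediate
24 | 8-bromo-4β-(2-ethoxyethoxy)-5,7,3',4'-tetra-O-benzyl-(+)-catechin | c9ccccc9COc1cc(OCc9ccccc9)c2c(c1Br)O[C@H](c1ccc(OCc9ccccc9)c(OCc9ccccc9)c1)[C@@H](O)[C@H]2OCCOCC | intermediate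
25 | 3-O-acetyl-8-bromo-4β-(2-ethoxyethoxy)-5,7,3',4'-tetra-O-benzyl-(+)-catechin | c9ccccc9COc1cc(OCc9ccccc9)c2c(c1Br)O[C@H](c1ccc(OCc9ccccc9)c(OCc9ccccc9)c1)[C@@H](OC(C)=O)[C@H]2OCCOCC | intermediate
26 | 3-O-acetyl-8-bromo-tetra-O-benzylcatechin-(4α→8)-hexa-O-benzylgallocatechin-(4β→8)-penta-O-benzylcatechin | c9ccccc9COc1cc(OCc9ccccc9)c2c(c1Br)O[C@H](c1ccc(OCc9ccccc9)c(OCc9ccccc9)c1)[C@@H](OC(C)=O)[C@@H]2c1c(OCc9ccccc9)cc(OCc9ccccc9)c2c1O[C@H](c1cc(OCc9ccccc9)c(OCc9ccccc9)c(OCc9ccccc9)c1)[C@@H](OCc9ccccc9)[C@H]2c1c(OCc9ccccc9)cc(OCc9ccccc9)c2c1O[C@H](c1ccc(OCc9ccccc9)c(OCc9ccccc9)c1)[C@@H](OCc9ccccc9)C2 | intermediate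
27 | 8-bromo-tetra-O-benzylcatechin-(4α→8)-hexa-O-benzylgallocatechin-(4β→8)-penta-O-benzylcatechin | c9ccccc9COc1cc(OCc9ccccc9)c2c(c1Br)O[C@H](c1ccc(OCc9ccccc9)c(OCc9ccccc9)c1)[C@@H](O)[C@@H]2c1c(OCc9ccccc9)cc(OCc9ccccc9)c2c1O[C@H](c1cc(OCc9ccccc9)c(OCc9ccccc9)c(OCc9ccccc9)c1)[C@@H](OCc9ccccc9)[C@H]2c1c(OCc9ccccc9)cc(OCc9ccccc9)c2c1O[C@H](c1ccc(OCc9ccccc9)c(OCc9ccccc9)c1)[C@@H](OCc9ccccc9)C2 | intermediate
28 | catechin-(4α→8)-gallocatechin-(4β→8)-catechin (CNP0302529.2) | Oc1cc(O)c2c(c1)O[C@H](c1ccc(O)c(O)c1)[C@@H](O)[C@@H]2c1c(O)cc(O)c2c1O[C@H](c1cc(O)c(O)c(O)c1)[C@@H](O)[C@H]2c1c(O)cc(O)c2c1O[C@H](c1ccc(O)c(O)c1)[C@@H](O)C2 | target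

## Step count and risks

Total steps: 18. Longest linear sequence: 12 steps from (+)-catechin (steps 1, 2, 3, 5, 6, 7, 8, 9, 12, 16, 17, 18).

Steps most likely to fail:

Step 7. The Michael step may give poor cis/trans or facial selectivity, the phenol may be O-acylated before sulfinate is lost, or base may epimerise C3 of the cis lactone. The fallback sets out from benzhydrol 9 and returns at lactone 14. Methyl benzyloxyacetate is converted with LiN(i-Pr)2 and Me3SiCl (THF, −78 °C) into (Z)-2-benzyloxy-1-methoxy-1-(trimethylsilyloxy)ethene F1. A chiral BINOL-derived phosphoric acid dehydrates 9 to the hydrogen-bonded o-quinone methide 12, and F1 adds to it in a Mukaiyama–Michael reaction to give methyl 2-benzyloxy-3-[4,6-bis(benzyloxy)-2-hydroxyphenyl]-3-(penta-O-benzylcatechin-8-yl)propanoate F2; its epimers at the diaryl carbon are diastereomers and can be separated, and the α-carbon is left unassigned. Catalytic TsOH in warm toluene lactonises F2 to 14 together with its C3 epimer, the 3,4-trans lactone F3. F3 is converged on 14 by deprotonation with LiN(SiMe3)2 at −78 °C and kinetic protonation of the enolate on the face away from the C4 aryl group.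

Step 12. Ionisation of the hindered anomeric sulfone may be slow, the oxocarbenium ion may lose the C3 proton (elimination to the chromene), or the aryl group may enter on the wrong face. The fallback sets out from lactol 15 and returns at 22. Excess Grignard reagent 20 deprotonates 15 and opens it to the bromomagnesium phenoxide of the α-benzyloxy aldehyde F4. Chelation-controlled (Cram-chelate) addition of 20 to the formyl group, opposite the diarylmethyl substituent, should give the 1,2-syn diol F5. Intramolecular Mitsunobu etherification (PPh3, diisopropyl azodicarboxylate, THF) then closes O1–C2 with inversion, which turns the syn alcohol into the 2,3-trans flavan 22.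

Step 16. Attack of the hindered dimer may be slow enough for the cation to decompose, attack may occur at C6 instead of C8, or 3,4-trans selectivity may be incomplete. The fallback sets out from 22 and returns at target 28. Hydrogenolysis of 22 (H2, Pd(OH)2/C) gives free gallocatechin-(4β→8)-catechin F6. (+)-Taxifolin is reduced with NaBH4 in ethanol to 2,3-trans-3,4-trans-leucocyanidin F7. Biomimetic condensation of F7 with F6 in water at pH 5 forms the C4–C8 bond through the unprotected flavan-4-yl cation, and 28 is separated from regio- and stereoisomers on Sephadex LH-20 and by preparative HPLC.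

Further compounds
F1 | step 7 | (Z)-2-benzyloxy-1-methoxy-1-(trimethylsilyloxy)ethene | CO/C(O[Si](C)(C)C)=C/OCc1ccccc1
F2 | step 7 | methyl 2-benzyloxy-3-[4,6-bis(benzyloxy)-2-hydroxyphenyl]-3-(penta-O-benzylcatechin-8-yl)propanoate | COC(=O)C(OCc9ccccc9)[C@H](c1c(O)cc(OCc9ccccc9)cc1OCc9ccccc9)c1c(OCc9ccccc9)cc(OCc9ccccc9)c2c1O[C@H](c1ccc(OCc9ccccc9)c(OCc9ccccc9)c1)[C@@H](OCc9ccccc9)C2
F3 | step 7 | 3,4-trans-3,5,7-tris(benzyloxy)-4-(penta-O-benzylcatechin-8-yl)chroman-2-one (C3 epimer of 14) | c9ccccc9COc1cc(OCc9ccccc9)c2c(c1)OC(=O)[C@H](OCc9ccccc9)[C@H]2c1c(OCc9ccccc9)cc(OCc9ccccc9)c2c1O[C@H](c1ccc(OCc9ccccc9)c(OCc9ccccc9)c1)[C@@H](OCc9ccccc9)C2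
F4 | step 12 | bromomagnesium phenoxide of 2-benzyloxy-3-[4,6-bis(benzyloxy)-2-hydroxyphenyl]-3-(penta-O-benzylcatechin-8-yl)propanal | O=C[C@@H](OCc9ccccc9)[C@H](c1c(O[Mg]Br)cc(OCc9ccccc9)cc1OCc9ccccc9)c1c(OCc9ccccc9)cc(OCc9ccccc9)c2c1O[C@H](c1ccc(OCc9ccccc9)c(OCc9ccccc9)c1)[C@@H](OCc9ccccc9)C2
F5 | step 12 | 1,2-syn-2-benzyloxy-3-[4,6-bis(benzyloxy)-2-hydroxyphenyl]-3-(penta-O-benzylcatechin-8-yl)-1-[3,4,5-tris(benzyloxy)phenyl]propan-1-ol | O[C@@H](c1cc(OCc9ccccc9)c(OCc9ccccc9)c(OCc9ccccc9)c1)[C@@H](OCc9ccccc9)[C@H](c1c(O)cc(OCc9ccccc9)cc1OCc9ccccc9)c1c(OCc9ccccc9)cc(OCc9ccccc9)c2c1O[C@H](c1ccc(OCc9ccccc9)c(OCc9ccccc9)c1)[C@@H](OCc9ccccc9)C2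
F6 | step 16 | gallocatechin-(4β→8)-catechin | Oc1cc(O)c2c(c1)O[C@H](c1cc(O)c(O)c(O)c1)[C@@H](O)[C@H]2c1c(O)cc(O)c2c1O[C@H](c1ccc(O)c(O)c1)[C@@H](O)C2
F7 | step 16 | 2,3-trans-3,4-trans-leucocyanidin | Oc1cc(O)c2c(c1)O[C@H](c1ccc(O)c(O)c1)[C@@H](O)[C@@H]2O
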